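## Retrosynthetic overview

1. The C3–O acyl bond is made last. Oleic acid is put on (3R)-β-cryptoxanthin after desilylation.
2. The strategy rests on the E-trisubstituted C13=C14 alkene with its methyl C20 and on the adjoining C14–C15 bond. This is the seam between the half carrying hydroxylated ring A (C1–C6) and the half carrying ring B (C1'–C6'). It is taken apart into the terminal alkyne C13≡C14, a methyl group from Me3Al and the C15 alkenyl bromide.
3. The same methylalumination–coupling cycle builds C9=C10/C19 and C9'=C10'/C19', with an E-bromoenyne as the C11–C14 unit. It also builds C13'=C14'/C20', with (E)-1-bromo-2-iodoethene as C15'=C15.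
4. Both C7–C10 enynes come from methyl ketones by enol phosphate elimination. One ketone is β-ionone. The other is its (3R)-silyloxy analogue, made from actinol by enol triflation and Heck alkenylation.
5. No ring is formed. Ring A, with the only stereocentre C3, is bought as actinol, and ring B is bought as β-ionone.

Key step: step 13

Remark on numbering: carotenoid numbering is used. C1–C6 is ring A, C7–C15 is the chain, C16–C20 are the methyl groups, and primed numbers refer to the ring B half.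

Assumption: (E)-1-bromo-2-iodoethene is treated as not purchasable and is made in step 1. All polyenes are handled under argon and with exclusion of light.

## Route

Step 1
Reactants: 1 acetylene
Product: 2 (E)-1-bromo-2-iodoethene
Conditions: IBr, 48% aq HBr, 0 °C, acetylene bubbled through
Reagents that add atoms: iodine monobromide, BrI
Why: Electrophilic halogen addition to the alkyne runs through a bridged iodonium ion that bromide opens from the opposite face, so anti addition should give the E-dihaloethene.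

Step 2
Reactants: 3 ethynyltrimethylsilane; 2 (E)-1-bromo-2-iodoethene
Product: 6 (E)-(4-bromobut-3-en-1-yn-1-yl)trimethylsilane, via lithium acetylide 4 (not isolated), via alkynylzinc bromide 5 (not isolated)
Conditions: n-BuLi, THF, −78 °C; ZnBr2, −78 → 0 °C; then 2 (1.1 equiv), Pd(PPh3)4 (2 mol %), THF, 0 → 23 °C
Reagents that add atoms: n-butyllithium, [Li]CCCC (Li of 4 only); zinc dibromide, Br[Zn]Br (Zn and Br of 5 only)
Why: In this Negishi alkynyl–alkenyl coupling zerovalent palladium inserts into the weaker C–I bond much faster than into C–Br and retains the E geometry, so the bromide is kept for the next coupling.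

Step 3
Reactants: 7 β-ionone
Product: 11 (E)-2-(but-1-en-3-yn-1-yl)-1,3,3-trimethylcyclohex-1-ene, via lithium enolate 8 (not isolated), via enol phosphate 9 (not isolated), via lithium acetylide 10 (not isolated)
Conditions: LiN(i-Pr)2 (1.05 equiv), THF, −78 °C; ClP(O)(OEt)2, −78 → 23 °C; then LiN(i-Pr)2 (2.3 equiv), THF, −78 → 23 °C; H2O
Reagents that add atoms: diethyl chlorophosphate, CCOP(=O)(Cl)OCC (held only in 9); lithium diisopropylamide, [Li]N(C(C)C)C(C)C (Li of 8 and 10 only)
Why: Kinetic deprotonation at the acetyl methyl, O-phosphorylation and base-induced loss of diethyl phosphate (enol phosphate elimination, methyl ketone to terminal alkyne) should give the C9'≡C10' enyne without touching the E-C7'=C8' bond.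

Step 4
Reactants: 11 (E)-2-(but-1-en-3-yn-1-yl)-1,3,3-trimethylcyclohex-1-ene; 12 trimethylaluminium; 6 (E)-(4-bromobut-3-en-1-yn-1-yl)trimethylsilane
Product: 15 trimethyl[(3E,5E,7E)-6-methyl-8-(2,6,6-trimethylcyclohex-1-en-1-yl)octa-3,5,7-trien-1-yn-1-yl]silane, via alkenylalane 13 (not isolated), via alkenylzinc chloride 14 (not isolated)
Conditions: Me3Al (2 equiv), Cp2ZrCl2 (0.25 equiv), CH2Cl2, 23 °C; volatiles off in vacuo; THF, ZnCl2 (1 equiv); 6 (1.05 equiv), Pd(PPh3)4 (5 mol %), THF, 23 °C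
Reagents that add atoms: trimethylaluminium 12, C[Al](C)C (methyl C19'; AlMe2 of 13); zinc dichloride, Cl[Zn]Cl (ZnCl of 14 only)
Why: Zirconium-catalysed syn methylalumination puts methyl C19' on internal C9' and aluminium on terminal C10', and the zinc-mediated Negishi alkenyl–alkenyl coupling with the E-bromide keeps the geometry of both partners.

Step 5
Reactants: 15 trimethyl[(3E,5E,7E)-6-methyl-8-(2,6,6-trimethylcyclohex-1-en-1-yl)octa-3,5,7-trien-1-yn-1-yl]silane
Product: 16 2-[(1E,3E,5E)-3-methylocta-1,3,5-trien-7-yn-1-yl]-1,3,3-trimethylcyclohex-1-ene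
Conditions: K2CO3, MeOH–THF, 23 °C
Reagents that add atoms: none
Why: Carbonate-promoted methanolysis of the alkynyl C–Si bond (protiodesilylation) is specific for sp-bound silicon and leaves the polyene alone.

Step 6
Reactants: 16 2-[(1E,3E,5E)-3-methylocta-1,3,5-trien-7-yn-1-yl]-1,3,3-trimethylcyclohex-1-ene; 12 trimethylaluminium; 2 (E)-1-bromo-2-iodoethene
Product: 19 2-[(1E,3E,5E,7E,9E)-10-bromo-3,7-dimethyldeca-1,3,5,7,9-pentaen-1-yl]-1,3,3-trimethylcyclohex-1-ene, via alkenylalane 17 (not isolated), via alkenylzinc chloride 18 (not isolated)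
Conditions: Me3Al (2 equiv), Cp2ZrCl2 (0.25 equiv), CH2Cl2, 23 °C; volatiles off in vacuo; THF, ZnCl2 (1 equiv); added slowly to 2 (2 equiv), Pd(PPh3)4 (5 mol %), THF, 0 → 23 °C, dark; used at once
Reagents that add atoms: trimethylaluminium 12, C[Al](C)C (methyl C20'; AlMe2 of 17); zinc dichloride, Cl[Zn]Cl (ZnCl of 18 only)
Why: In this second methylalumination–Negishi coupling cycle syn addition fixes 13'E with methyl C20' on C13', and because zerovalent palladium inserts into C–I far faster than into C–Br, slow addition of 18 to excess 2 should stop at monocoupling and keep the E-bromide at C15.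

Step 7
Reactants: 20 (4R,6R)-4-hydroxy-2,2,6-trimethylcyclohexanone (actinol)
Product: 21 (4R,6R)-4-(tert-butyldimethylsilyloxy)-2,2,6-trimethylcyclohexanone
Conditions: TBSCl, imidazole, DMF, 23 °C
Reagents that add atoms: tert-butyldimethylsilyl chloride, CC(C)(C)[Si](C)(C)Cl
Why: Imidazole-promoted O-silylation of the secondary alcohol does not break the C–O bond, so the carbinol centre (future C3, R) is carried over from the chiral pool.

Step 8
Reactants: 21 (4R,6R)-4-(tert-butyldimethylsilyloxy)-2,2,6-trimethylcyclohexanone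
Product: 23 (4R)-4-(tert-butyldimethylsilyloxy)-2,6,6-trimethylcyclohex-1-en-1-yl trifluoromethanesulfonate, via lithium enolate 22 (not isolated)
Conditions: LiN(i-Pr)2 (1.2 equiv), THF, −78 → 0 °C; PhNTf2 (1.2 equiv), 0 → 23 °C
Reagents that add atoms: N-phenylbis(trifluoromethanesulfonimide), O=S(=O)(N(c1ccccc1)S(=O)(=O)C(F)(F)F)C(F)(F)F; lithium diisopropylamide, [Li]N(C(C)C)C(C)C (Li of 22 only)
Why: Only one α-carbon bears hydrogen, so enolisation is regiochemically unambiguous and O-triflation (enol triflate formation) fixes the tetrasubstituted C5=C6 alkene, while the silyloxy carbon, γ to the carbonyl, can neither epimerise nor eliminate.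

Step 9
Reactants: 23 (4R)-4-(tert-butyldimethylsilyloxy)-2,6,6-trimethylcyclohex-1-en-1-yl trifluoromethanesulfonate; 24 but-3-en-2-one (methyl vinyl ketone)
Product: 25 (E)-4-[(4R)-4-(tert-butyldimethylsilyloxy)-2,6,6-trimethylcyclohex-1-en-1-yl]but-3-en-2-one
Conditions: 24 (5 equiv), Pd(OAc)2 (5 mol %), PPh3 (10 mol %), Et3N (3 equiv), DMF, 70 °C
Reagents that add atoms: but-3-en-2-one 24, C=CC(C)=O
Why: In this Mizoroki–Heck alkenylation of an enol triflate the alkenylpalladium adds to the unsubstituted terminus of the enone, and syn β-hydride elimination should give the E-C7=C8 dienone.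

Step 10
Reactants: 25 (E)-4-[(4R)-4-(tert-butyldimethylsilyloxy)-2,6,6-trimethylcyclohex-1-en-1-yl]but-3-en-2-one
Product: 29 (R)-{[4-((E)-but-1-en-3-yn-1-yl)-3,5,5-trimethylcyclohex-3-en-1-yl]oxy}(tert-butyl)dimethylsilane, via lithium enolate 26 (not isolated), via enol phosphate 27 (not isolated), via lithium acetylide 28 (not isolated)
Conditions: LiN(i-Pr)2 (1.05 equiv), THF, −78 °C; ClP(O)(OEt)2, −78 → 23 °C; then LiN(i-Pr)2 (2.3 equiv), THF, −78 → 0 °C; H2O
Reagents that add atoms: diethyl chlorophosphate, CCOP(=O)(Cl)OCC (held only in 27); lithium diisopropylamide, [Li]N(C(C)C)C(C)C (Li of 26 and 28 only)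
Why: This is the enol phosphate elimination of step 3, and at −78 °C the amide base removes the acetyl proton faster than the vinylogous C4 and C18 protons, so the C3 silyl ether and its stereocentre should stay untouched.

Step 11
Reactants: 29 (R)-{[4-((E)-but-1-en-3-yn-1-yl)-3,5,5-trimethylcyclohex-3-en-1-yl]oxy}(tert-butyl)dimethylsilane; 12 trimethylaluminium; 6 (E)-(4-bromobut-3-en-1-yn-1-yl)trimethylsilane
Product: 32 (R)-tert-butyldimethyl{[3,5,5-trimethyl-4-((1E,3E,5E)-3-methyl-8-(trimethylsilyl)octa-1,3,5-trien-7-yn-1-yl)cyclohex-3-en-1-yl]oxy}silane, via alkenylalane 30 (not isolated), via alkenylzinc chloride 31 (not isolated)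
Conditions: Me3Al (2 equiv), Cp2ZrCl2 (0.25 equiv), CH2Cl2, 23 °C; volatiles off in vacuo; THF, ZnCl2 (1 equiv); 6 (1.05 equiv), Pd(PPh3)4 (5 mol %), THF, 23 °C
Reagents that add atoms: trimethylaluminium 12, C[Al](C)C (methyl C19; AlMe2 of 30); zinc dichloride, Cl[Zn]Cl (ZnCl of 31 only)
Why: Zirconium-catalysed syn methylalumination puts methyl C19 on C9 and aluminium on C10, the stereoretentive Negishi coupling adds C11–C14, and the silyl ether tolerates the alane.

Step 12
Reactants: 32 (R)-tert-butyldimethyl{[3,5,5-trimethyl-4-((1E,3E,5E)-3-methyl-8-(trimethylsilyl)octa-1,3,5-trien-7-yn-1-yl)cyclohex-3-en-1-yl]oxy}silane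
Product: 33 (R)-tert-butyldimethyl{[3,5,5-trimethyl-4-((1E,3E,5E)-3-methylocta-1,3,5-trien-7-yn-1-yl)cyclohex-3-en-1-yl]oxy}silane
Conditions: K2CO3, MeOH–THF, 23 °C
Reagents that add atoms: none
Why: Carbonate-promoted methanolysis (protiodesilylation) cleaves only the alkynyl C–Si bond, since the hindered secondary tert-butyldimethylsilyl ether is stable to K2CO3 in methanol.

Step 13
Reactants: 33 (R)-tert-butyldimethyl{[3,5,5-trimethyl-4-((1E,3E,5E)-3-methylocta-1,3,5-trien-7-yn-1-yl)cyclohex-3-en-1-yl]oxy}silane; 12 trimethylaluminium; 19 2-[(1E,3E,5E,7E,9E)-10-bromo-3,7-dimethyldeca-1,3,5,7,9-pentaen-1-yl]-1,3,3-trimethylcyclohex-1-ene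
Product: 36 (3R)-β-cryptoxanthin tert-butyldimethylsilyl ether, via alkenylalane 34 (not isolated), via alkenylzinc chloride 35 (not isolated)
Conditions: 33 (1.15 equiv), Me3Al (2 equiv), Cp2ZrCl2 (0.25 equiv), CH2Cl2, 23 °C, dark; volatiles off in vacuo; THF, ZnCl2 (1.15 equiv), 0 °C; then 19 (1.0 equiv), Pd(PPh3)4 (5 mol %), THF, 23 °C, dark
Reagents that add atoms: trimethylaluminium 12, C[Al](C)C (methyl C20; AlMe2 of 34); zinc dichloride, Cl[Zn]Cl (ZnCl of 35 only)
Why: Cp2ZrCl2 and Me3Al form a chloride-bridged, strongly polarised methylzirconocene that adds methyl and metal across C13≡C14 of 33 through a four-centre syn transition state and passes the alkenyl group back to aluminium, giving alane 34 with methyl C20 on C13 and aluminium on C14. After the surplus Me3Al has been stripped off (methylzinc species would otherwise methylate the bromide), ZnCl2 takes over the alkenyl group as 35, zerovalent palladium inserts into the C15–Br bond of 19, and transmetalation and reductive elimination form C14–C15, all with retention of alkene geometry. The closest known reaction type is the zirconium-catalysed methylalumination of terminal enynes followed by Negishi alkenyl–alkenyl coupling, the cycle already run in steps 4, 6 and 11. No ring is closed and no stereocentre is created, and C3 is remote with a silyl ether that is inert to the alane. The step needs regioselectivity (methyl to the internal carbon) and clean syn addition: the first follows from the terminal alkyne, whose unsubstituted C14 takes the bulky metal, and the second from the concerted insertion, so that C12 and C15 end up trans (13E). The 15E geometry is brought in by 19, and chemoselectivity rests on alkenyl transfer from zinc to palladium being much faster than methyl transfer.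

Step 14
Reactants: 36 (3R)-β-cryptoxanthin tert-butyldimethylsilyl ether
Product: 37 (3R)-β-cryptoxanthin
Conditions: Bu4NF, THF, 0 → 23 °C, dark; H2O
Reagents that add atoms: none
Why: Fluoride-driven cleavage of the Si–O bond (desilylation) is neutral toward the polyene and does not break C3–O, so the R configuration is retained.

Step 15
Reactants: 37 (3R)-β-cryptoxanthin; 38 oleic acid
Product: 40 (3R)-β-cryptoxanthin oleate (CNP0152321.1), via O-acylisourea 39 (not isolated)
Conditions: 38 (1.3 equiv), DCC (1.4 equiv), DMAP (0.2 equiv), CH2Cl2, 0 → 23 °C, dark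
Reagents that add atoms: oleic acid 38, CCCCCCCC/C=C\CCCCCCCC(=O)O; N,N'-dicyclohexylcarbodiimide, C1CCC(CC1)N=C=NC1CCCCC1 (held only in 39)
Why: In this Steglich esterification the acid is activated as the O-acylisourea and handed on by DMAP to the C3 hydroxyl, so acylation occurs at oxygen with C3 (R), the Z-alkene of the acid and the all-E polyene unchanged.

## Compound list

1 | acetylene | C#C | starting material
2 | (E)-1-bromo-2-iodoethene | Br/C=C/I | intermediate
3 | ethynyltrimethylsilane | C#C[Si](C)(C)C | starting material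
4 | lithium (trimethylsilyl)acetylide | [Li]C#C[Si](C)(C)C | intermediate
5 | bromo[(trimethylsilyl)ethynyl]zinc | Br[Zn]C#C[Si](C)(C)C | intermediate
6 | (E)-(4-bromobut-3-en-1-yn-1-yl)trimethylsilane | Br/C=C/C#C[Si](C)(C)C | intermediate
7 | β-ionone | CC(=O)/C=C/C1=C(C)CCCC1(C)C | starting material
8 | lithium (E)-4-(2,6,6-trimethylcyclohex-1-en-1-yl)buta-1,3-dien-2-olate | [Li]OC(=C)/C=C/C1=C(C)CCCC1(C)C | intermediate
9 | diethyl (E)-4-(2,6,6-trimethylcyclohex-1-en-1-yl)buta-1,3-dien-2-yl phosphate | CCOP(=O)(OCC)OC(=C)/C=C/C1=C(C)CCCC1(C)C | intermediate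
10 | lithium acetylide of 11 | [Li]C#C/C=C/C1=C(C)CCCC1(C)C | intermediate
11 | (E)-2-(but-1-en-3-yn-1-yl)-1,3,3-trimethylcyclohex-1-ene | C#C/C=C/C1=C(C)CCCC1(C)C | intermediate
12 | trimethylaluminium | C[Al](C)C | starting material
13 | dimethyl[(1E,3E)-2-methyl-4-(2,6,6-trimethylcyclohex-1-en-1-yl)buta-1,3-dien-1-yl]alane | C[Al](C)/C=C(C)/C=C/C1=C(C)CCCC1(C)C | intermediate
14 | chloro[(1E,3E)-2-methyl-4-(2,6,6-trimethylcyclohex-1-en-1-yl)buta-1,3-dien-1-yl]zinc | Cl[Zn]/C=C(C)/C=C/C1=C(C)CCCC1(C)C | intermediate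
15 | trimethyl[(3E,5E,7E)-6-methyl-8-(2,6,6-trimethylcyclohex-1-en-1-yl)octa-3,5,7-trien-1-yn-1-yl]silane | C[Si](C)(C)C#C/C=C/C=C(C)/C=C/C1=C(C)CCCC1(C)C | intermediate
16 | 2-[(1E,3E,5E)-3-methylocta-1,3,5-trien-7-yn-1-yl]-1,3,3-trimethylcyclohex-1-ene | C#C/C=C/C=C(C)/C=C/C1=C(C)CCCC1(C)C | intermediate
17 | [(1E,3E,5E,7E)-2,6-dimethyl-8-(2,6,6-trimethylcyclohex-1-en-1-yl)octa-1,3,5,7-tetraen-1-yl]dimethylalane | C[Al](C)/C=C(C)/C=C/C=C(C)/C=C/C1=C(C)CCCC1(C)C | intermediate
18 | chloro[(1E,3E,5E,7E)-2,6-dimethyl-8-(2,6,6-trimethylcyclohex-1-en-1-yl)octa-1,3,5,7-tetraen-1-yl]zinc | Cl[Zn]/C=C(C)/C=C/C=C(C)/C=C/C1=C(C)CCCC1(C)C | intermediate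
19 | 2-[(1E,3E,5E,7E,9E)-10-bromo-3,7-dimethyldeca-1,3,5,7,9-pentaen-1-yl]-1,3,3-trimethylcyclohex-1-ene (C15–C7' pentaenyl bromide) | Br/C=C/C=C(C)/C=C/C=C(C)/C=C/C1=C(C)CCCC1(C)C | intermediate
20 | (4R,6R)-4-hydroxy-2,2,6-trimethylcyclohexanone (actinol) | O[C@@H]1C[C@@H](C)C(=O)C(C)(C)C1 | starting material
21 | (4R,6R)-4-(tert-butyldimethylsilyloxy)-2,2,6-trimethylcyclohexanone | CC(C)(C)[Si](C)(C)O[C@@H]1C[C@@H](C)C(=O)C(C)(C)C1 | intermediate
22 | lithium (4R)-4-(tert-butyldimethylsilyloxy)-2,6,6-trimethylcyclohex-1-en-1-olate | CC(C)(C)[Si](C)(C)O[C@@H]1CC(C)=C(O[Li])C(C)(C)C1 | intermediate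
23 | (4R)-4-(tert-butyldimethylsilyloxy)-2,6,6-trimethylcyclohex-1-en-1-yl trifluoromethanesulfonate | CC(C)(C)[Si](C)(C)O[C@@H]1CC(C)=C(OS(=O)(=O)C(F)(F)F)C(C)(C)C1 | intermediate
24 | but-3-en-2-one (methyl vinyl ketone) | C=CC(C)=O | starting material
25 | (E)-4-[(4R)-4-(tert-butyldimethylsilyloxy)-2,6,6-trimethylcyclohex-1-en-1-yl]but-3-en-2-one | CC(C)(C)[Si](C)(C)O[C@@H]1CC(C)=C(/C=C/C(C)=O)C(C)(C)C1 | intermediate
26 | lithium dienolate of 25 (acetyl carbon deprotonated) | CC(C)(C)[Si](C)(C)O[C@@H]1CC(C)=C(/C=C/C(=C)O[Li])C(C)(C)C1 | intermediate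
27 | diethyl enol phosphate of 25 | CC(C)(C)[Si](C)(C)O[C@@H]1CC(C)=C(/C=C/C(=C)OP(=O)(OCC)OCC)C(C)(C)C1 | intermediate
28 | lithium acetylide of 29 | CC(C)(C)[Si](C)(C)O[C@@H]1CC(C)=C(/C=C/C#C[Li])C(C)(C)C1 | intermediate
29 | (R)-{[4-((E)-but-1-en-3-yn-1-yl)-3,5,5-trimethylcyclohex-3-en-1-yl]oxy}(tert-butyl)dimethylsilane | CC(C)(C)[Si](C)(C)O[C@@H]1CC(C)=C(/C=C/C#C)C(C)(C)C1 | intermediate
30 | {(1E,3E)-4-[(4R)-4-(tert-butyldimethylsilyloxy)-2,6,6-trimethylcyclohex-1-en-1-yl]-2-methylbuta-1,3-dien-1-yl}dimethylalane | CC(C)(C)[Si](C)(C)O[C@@H]1CC(C)=C(/C=C/C(C)=C/[Al](C)C)C(C)(C)C1 | intermediate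
31 | {(1E,3E)-4-[(4R)-4-(tert-butyldimethylsilyloxy)-2,6,6-trimethylcyclohex-1-en-1-yl]-2-methylbuta-1,3-dien-1-yl}chlorozinc | CC(C)(C)[Si](C)(C)O[C@@H]1CC(C)=C(/C=C/C(C)=C/[Zn]Cl)C(C)(C)C1 | intermediate
32 | (R)-tert-butyldimethyl{[3,5,5-trimethyl-4-((1E,3E,5E)-3-methyl-8-(trimethylsilyl)octa-1,3,5-trien-7-yn-1-yl)cyclohex-3-en-1-yl]oxy}silane | CC(C)(C)[Si](C)(C)O[C@@H]1CC(C)=C(/C=C/C(C)=C/C=C/C#C[Si](C)(C)C)C(C)(C)C1 | intermediate
33 | (R)-tert-butyldimethyl{[3,5,5-trimethyl-4-((1E,3E,5E)-3-methylocta-1,3,5-trien-7-yn-1-yl)cyclohex-3-en-1-yl]oxy}silane (C7–C14 tetraenyne) | CC(C)(C)[Si](C)(C)O[C@@H]1CC(C)=C(/C=C/C(C)=C/C=C/C#C)C(C)(C)C1 | intermediate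
34 | C14 dimethylalane from 33 (methyl C20 on C13, 13E) | CC(C)(C)[Si](C)(C)O[C@@H]1CC(C)=C(/C=C/C(C)=C/C=C/C(C)=C/[Al](C)C)C(C)(C)C1 | intermediate
35 | C14 chlorozinc reagent from 34 | CC(C)(C)[Si](C)(C)O[C@@H]1CC(C)=C(/C=C/C(C)=C/C=C/C(C)=C/[Zn]Cl)C(C)(C)C1 | intermediate
36 | (3R)-β-cryptoxanthin tert-butyldimethylsilyl ether | CC(C)(C)[Si](C)(C)O[C@@H]1CC(C)=C(/C=C/C(C)=C/C=C/C(C)=C/C=C/C=C(C)/C=C/C=C(C)/C=C/C2=C(C)CCCC2(C)C)C(C)(C)C1 | intermediate
37 | (3R)-β-cryptoxanthin | O[C@@H]1CC(C)=C(/C=C/C(C)=C/C=C/C(C)=C/C=C/C=C(C)/C=C/C=C(C)/C=C/C2=C(C)CCCC2(C)C)C(C)(C)C1 | intermediate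
38 | oleic acid | CCCCCCCC/C=C\CCCCCCCC(=O)O | starting material
39 | O-oleoyl-N,N'-dicyclohexylisourea | CCCCCCCC/C=C\CCCCCCCC(=O)OC(=NC1CCCCC1)NC1CCCCC1 | intermediate
40 | (3R)-β-cryptoxanthin oleate (CNP0152321.1) | CCCCCCCC/C=C\CCCCCCCC(=O)O[C@@H]1CC(C)=C(/C=C/C(C)=C/C=C/C(C)=C/C=C/C=C(C)/C=C/C=C(C)/C=C/C2=C(C)CCCC2(C)C)C(C)(C)C1 | target

## Step count

Total step count: 15.
Longest linear sequence: 9 steps (20 → 40, steps 7–15).

## Steps most likely to fail

**Step 13.** Methylalumination of the long, electron-rich tetraenyne may be slow or incomplete. Residual methylmetal species may transfer methyl to the palladium intermediate. The labile bromide may decompose or lose its geometry while it waits for transmetalation.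

- Fallback: the two bond formations are separated and the polarity of the coupling is reversed, so that both partners can be isolated and purified. It sets out from 33 and 16 and comes back at 36.
- Alane 34 is made from 33 as before but is quenched with I2 (THF, −30 °C) to the (13E)-C14 alkenyl iodide F1. C13–C20 and the 13E geometry are thus still set by carboalumination.
- From 16, zinc reagent 18 is made as in step 6. It is coupled not with 2 but with commercial (E)-2-bromovinylboronic acid MIDA ester (CN1CC(=O)OB(/C=C/Br)OC(=O)C1) under Negishi conditions (Pd(OAc)2, SPhos, THF, 0 → 23 °C). This gives the bench-stable pentaenyl MIDA boronate F2.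
- Aqueous NaOH in THF releases the pentaenylboronic acid F3. Suzuki–Miyaura coupling of F3 with F1 (Pd(OAc)2, SPhos, 23 °C, dark) forms C14–C15 and gives 36.

**Step 10.** Vinylogous deprotonation at C4 or C18 may compete and lead to loss of silanolate. The elimination of the enol phosphate may also stop short or drift toward an allene.

- Fallback: the methyl ketone is avoided, and the alkyne carbon is added to an aldehyde that has no acidic α-hydrogen. It sets out from 23 and comes back at 29.
- Stille coupling of 23 with (E)-3-(tributylstannyl)prop-2-en-1-ol (Pd2(dba)3, AsPh3, LiCl, NMP, 55 °C) gives the (E)-dienol F4.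
- MnO2 in CH2Cl2 oxidises F4 to the (E)-dienal F5.
- Lithiated trimethylsilyldiazomethane (THF, −78 → 0 °C, Colvin rearrangement) turns the formyl group of F5 into the terminal alkyne of 29.

**Step 9.** Oxidative addition and migratory insertion may be slow at the tetrasubstituted triflate, which is flanked on both sides. Reduction or hydrolysis of the triflate and polymerisation of the enone may then take over.

- Fallback: a slim sp-carbon nucleophile is coupled first, and the E-alkene and the ketone are set afterwards. It sets out from 23 and comes back at 25.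
- Sonogashira coupling of 23 with but-3-yn-2-ol (PdCl2(PPh3)2, CuI, Et3N, DMF, 50 °C) gives the enynol F6.
- Hydroxyl-directed trans-hydroalumination with NaAlH2(OCH2CH2OMe)2 (THF, 0 → 23 °C), followed by protonolysis, gives the (E)-dienol F7.
- MnO2 in CH2Cl2 oxidises the allylic alcohol of F7 to 25. The carbinol centre of F6 and F7 may be a mixture, since this oxidation erases it.

## Further compounds

F1 | step 13 | (R)-tert-butyl{[4-((1E,3E,5E,7E)-8-iodo-3,7-dimethylocta-1,3,5,7-tetraen-1-yl)-3,5,5-trimethylcyclohex-3-en-1-yl]oxy}dimethylsilane | CC(C)(C)[Si](C)(C)O[C@@H]1CC(C)=C(/C=C/C(C)=C/C=C/C(C)=C/I)C(C)(C)C1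
F2 | step 13 | 2-[(1E,3E,5E,7E,9E)-4,8-dimethyl-10-(2,6,6-trimethylcyclohex-1-en-1-yl)deca-1,3,5,7,9-pentaen-1-yl]-6-methyl-1,3,6,2-dioxazaborocane-4,8-dione | CN1CC(=O)OB(/C=C/C=C(C)/C=C/C=C(C)/C=C/C2=C(C)CCCC2(C)C)OC(=O)C1
F3 | step 13 | [(1E,3E,5E,7E,9E)-4,8-dimethyl-10-(2,6,6-trimethylcyclohex-1-en-1-yl)deca-1,3,5,7,9-pentaen-1-yl]boronic acid | OB(O)/C=C/C=C(C)/C=C/C=C(C)/C=C/C1=C(C)CCCC1(C)C
F4 | step 10 | (E)-3-[(4R)-4-(tert-butyldimethylsilyloxy)-2,6,6-trimethylcyclohex-1-en-1-yl]prop-2-en-1-ol | CC(C)(C)[Si](C)(C)O[C@@H]1CC(C)=C(/C=C/CO)C(C)(C)C1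
F5 | step 10 | (E)-3-[(4R)-4-(tert-butyldimethylsilyloxy)-2,6,6-trimethylcyclohex-1-en-1-yl]prop-2-enal | CC(C)(C)[Si](C)(C)O[C@@H]1CC(C)=C(/C=C/C=O)C(C)(C)C1
F6 | step 9 | 4-[(4R)-4-(tert-butyldimethylsilyloxy)-2,6,6-trimethylcyclohex-1-en-1-yl]but-3-yn-2-ol (both carbinol epimers) | CC(C)(C)[Si](C)(C)O[C@@H]1CC(C)=C(C#CC(C)O)C(C)(C)C1
F7 | step 9 | (E)-4-[(4R)-4-(tert-butyldimethylsilyloxy)-2,6,6-trimethylcyclohex-1-en-1-yl]but-3-en-2-ol (both carbinol epimers) | CC(C)(C)[Si](C)(C)O[C@@H]1CC(C)=C(/C=C/C(C)O)C(C)(C)C1
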